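**Retrosynthetic overview**
- Feature: in ring A the oxygens on C5 and C8 are para to each other, C6 carries H and C7 carries OMe. C5–C6–C7–C8 is therefore the carbon square of 3-methoxycyclobutene-1,2-dione, and C4a=C8a is the C3=C2 double bond of a 6-aryl-4-pyranone (ring C).
- Disconnections: (a) the O–CH3 bond at C8, made by methylating the non-chelated OH of the 5,8-hydroquinone; (b) C4a–C5, by retro six-electron closure and retro four-electron opening back to a 4-hydroxy-4-(4-oxopyran-2-yl)cyclobutenone; (c) C8–C8a, from a pyranon-2-yl Grignard reagent and the true ketone carbonyl of methyl semisquarate.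
- Direct lithiation is not the first choice for the pyranonyl nucleophile, because carbonyl-guided C3/C5 deprotonation, ring opening and self-addition all threaten. Instead the C–H next to O1 is zincated with TMPZnCl·LiCl and iodinated, and the iodide is exchanged with iPrMgCl·LiCl.
- (d) Ring C comes from the enolate of (E)-4-methoxybut-3-en-2-one and 2,3,4,5-tetramethoxybenzoyl chloride, followed by acid ring closure. The acid chloride comes from 1,2,3,4-tetramethoxybenzene by ortho-lithiation and carboxylation.
- Ring order: B (bought), C (step 5), four-membered ring attached (step 7), A (step 8).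

Key step: step 8

Remark: the cyclobutenone precursor of the key step is made and used as the racemate, because its only stereocentre is lost in the ring expansion and the target has none.

**Step 1**
Reactants: 1 dimethyl squarate (3,4-dimethoxycyclobut-3-ene-1,2-dione)
Product: 3 3-methoxycyclobut-3-ene-1,2-dione (methyl semisquarate), via hydroxycyclobutenone 2 (not isolated)
Conditions: LiAlH(OtBu)3 (1.05 equiv), THF, −78 → −20 °C; 1 M HCl; crude 2, conc. HCl (cat.), CH2Cl2, rt
Reagents that add atoms: none
Why: The bulky hydride makes a single 1,2-reduction of one squarate carbonyl to racemic 2, and acid then ionises the allylic hydroxyl and expels methanol from the resulting hemiketal (the standard squarate-to-cyclobutenedione carbonyl transposition), which leaves H on the ring carbon.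

**Step 2**
Reactants: 4 1,2,3,4-tetramethoxybenzene
Product: 6 2,3,4,5-tetramethoxybenzoic acid, via aryllithium 5 (not isolated)
Conditions: nBuLi, TMEDA, THF, 0 °C; CO2, −78 °C → rt; 1 M HCl
Reagents that add atoms: carbon dioxide, O=C=O
Why: In this directed ortho-metalation the flanking methoxy group guides nBuLi to the adjacent C–H (the two ring hydrogens are equivalent by symmetry), and carboxylation of 5 gives the acid.

**Step 3**
Reactants: 6 2,3,4,5-tetramethoxybenzoic acid
Product: 7 2,3,4,5-tetramethoxybenzoyl chloride
Conditions: (COCl)2, DMF (cat.), CH2Cl2, 0 °C → rt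
Reagents that add atoms: oxalyl chloride, O=C(Cl)C(=O)Cl
Why: Vilsmeier-type activation turns the acid into its chloride under mild conditions that leave the four aryl methyl ethers untouched.

**Step 4**
Reactants: 7 2,3,4,5-tetramethoxybenzoyl chloride; 8 (E)-4-methoxybut-3-en-2-one
Product: 10 (E)-5-methoxy-1-(2,3,4,5-tetramethoxyphenyl)pent-4-ene-1,3-dione (largely enolised), via lithium enolate 9 (not isolated)
Conditions: 8 (2.1 equiv), LiN(SiMe3)2 (2.1 equiv), THF, −78 °C; 7 (1.0 equiv), −78 °C; cold 1 M HCl
Reagents that add atoms: none
Why: Kinetic deprotonation of the methyl group gives cross-conjugated enolate 9, which is C-acylated by the acid chloride (crossed Claisen-type acylation), while the second equivalent of 9 takes up the acidic proton of 10 and returns as 8 on quenching.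

**Step 5**
Reactants: 10 (E)-5-methoxy-1-(2,3,4,5-tetramethoxyphenyl)pent-4-ene-1,3-dione
Product: 11 2-(2,3,4,5-tetramethoxyphenyl)-4H-pyran-4-one
Conditions: CF3CO2H, toluene, rt
Reagents that add atoms: none
Why: Acid-catalysed 6-endo oxa-Michael addition of the aroyl enol oxygen to the β-methoxyenone and loss of methanol (addition–elimination) closes ring C, which is the established γ-pyranone synthesis from such diketones.

**Step 6**
Reactants: 11 2-(2,3,4,5-tetramethoxyphenyl)-4H-pyran-4-one
Product: 13 2-iodo-6-(2,3,4,5-tetramethoxyphenyl)-4H-pyran-4-one, via pyranonylzinc chloride 12 (not isolated)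
Conditions: TMPZnCl·LiCl (TMP = 2,2,6,6-tetramethylpiperidin-1-yl, 1.3 equiv), THF, 25 °C; I2, THF, 0 °C
Reagents that add atoms: iodine, II
Why: This is deprotonative zincation followed by iodolysis; without added Lewis acid the TMP-zinc base removes the most acidic ring proton, the one beside O1, as it does at C2 of chromones that have both C2–H and C3–H free, and the covalent carbon–zinc bond neither attacks a second pyranone nor triggers the ring-opening β-elimination open to C3/C5-metalated species.

**Step 7**
Reactants: 13 2-iodo-6-(2,3,4,5-tetramethoxyphenyl)-4H-pyran-4-one; 3 3-methoxycyclobut-3-ene-1,2-dione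
Product: 15 racemic 4-hydroxy-3-methoxy-4-[4-oxo-6-(2,3,4,5-tetramethoxyphenyl)-4H-pyran-2-yl]cyclobut-2-en-1-one, via pyranonylmagnesium chloride 14 (not isolated)
Conditions: iPrMgCl·LiCl (1.05 equiv), THF, −78 → −60 °C; cannulated into 3 (1.2 equiv), THF, −78 → −40 °C; sat. aq NH4Cl, −40 °C
Reagents that add atoms: none
Why: Iodine–magnesium exchange on the electron-poor alkenyl iodide should outrun attack on the weakly electrophilic pyranone carbonyl, and 14 then adds 1,2 to the only true ketone of 3, the carbonyl next to C–OMe (the other is deactivated as a vinylogous ester), which places H on the future C6 and OMe on the future C7, while the new carbinol centre forms as a racemate and is erased in step 8.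

**Step 8**
Reactants: 15 racemic 4-hydroxy-3-methoxy-4-[4-oxo-6-(2,3,4,5-tetramethoxyphenyl)-4H-pyran-2-yl]cyclobut-2-en-1-one
Product: 18 5,8-dihydroxy-7-methoxy-2-(2,3,4,5-tetramethoxyphenyl)-4H-chromen-4-one, via dienylketene 16 (not isolated), via cyclohexadienone 17 (not isolated)
Conditions: degassed p-xylene (0.01 M), 138 °C, Ar, dark
Reagents that add atoms: none
Why: Proposed new method: at about 140 °C the C1–C4 bond of the cyclobutenone breaks in a conrotatory four-electron electrocyclic opening, and because a donor on C4 prefers to turn outward, the hydroxyl ends up anti and the pyranonyl group syn to the ketene arm in 16. The ketene carbon (future C5) then joins pyranone C3 (future C4a) in a disrotatory six-electron electrocyclisation over the ketene C=C, the enol C=C and the pyranone C2=C3 bond, which closes ring A as a six-membered carbocycle and gives 17; its C4a–H lies between two carbonyl groups, so enolisation to the aromatic hydroquinone 18 should be immediate and irreversible. The closest known reaction type is the thermal ring expansion of 4-aryl-, 4-heteroaryl- and 4-(cyclic enol ether)-substituted 4-hydroxycyclobutenones to hydroquinones, but a 4-oxopyran-2-yl group has not served as the two-electron partner, hence the label. It should work because the polarity is matched (pyranone C3 is the β carbon of the O1–C2=C3 enol ether, the ketene carbon is the electrophile) and because 4-pyranone has little aromatic stabilisation to give up in 17. Site selectivity needs no steering, since the attachment carbon has only one carbon neighbour (the other is O1) and the H/OMe pattern was fixed in step 7; the selectivity that matters is outward rotation of OH, secured by a purely thermal reaction in the dark, because inward rotation (the photochemical mode) would end in lactonisation. No stereocentre survives, as the carbinol centre becomes sp2 in 16 and the transient C4a centre of 17 is lost on enolisation; high dilution and exclusion of air limit ketene capture by hydroxyl groups and oxidation of the hydroquinone.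

**Step 9**
Reactants: 18 5,8-dihydroxy-7-methoxy-2-(2,3,4,5-tetramethoxyphenyl)-4H-chromen-4-one
Product: 19 5-hydroxy-7,8-dimethoxy-2-(2,3,4,5-tetramethoxyphenyl)-4H-chromen-4-one (target)
Conditions: MeI (1.05 equiv), K2CO3 (1.1 equiv), acetone, Ar, rt → 40 °C
Reagents that add atoms: iodomethane, CI
Why: In this Williamson O-methylation under stoichiometric control, the C5 hydroxyl is held in a six-membered hydrogen bond to the C4 carbonyl and is far less acidic and nucleophilic than the free C8 hydroxyl, which is the classical basis for partial methylation of 5,8-dihydroxyflavones.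

**Compound list**
1 | dimethyl squarate | COC1=C(OC)C(=O)C1=O | starting material
2 | racemic 4-hydroxy-2,3-dimethoxycyclobut-2-en-1-one | COC1=C(OC)C(O)C1=O | intermediate
3 | 3-methoxycyclobut-3-ene-1,2-dione | COC1=CC(=O)C1=O | intermediate
4 | 1,2,3,4-tetramethoxybenzene | COc1ccc(OC)c(OC)c1OC | starting material
5 | (2,3,4,5-tetramethoxyphenyl)lithium | [Li]c1cc(OC)c(OC)c(OC)c1OC | intermediate
6 | 2,3,4,5-tetramethoxybenzoic acid | COc1cc(C(=O)O)c(OC)c(OC)c1OC | intermediate
7 | 2,3,4,5-tetramethoxybenzoyl chloride | COc1cc(C(=O)Cl)c(OC)c(OC)c1OC | intermediate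
8 | (E)-4-methoxybut-3-en-2-one | CO/C=C/C(C)=O | starting material
9 | lithium (E)-4-methoxybuta-1,3-dien-2-olate | CO/C=C/C(=C)O[Li] | intermediate
10 | (E)-5-methoxy-1-(2,3,4,5-tetramethoxyphenyl)pent-4-ene-1,3-dione | CO/C=C/C(=O)CC(=O)c1cc(OC)c(OC)c(OC)c1OC | intermediate
11 | 2-(2,3,4,5-tetramethoxyphenyl)-4H-pyran-4-one | COc1cc(-c2cc(=O)cco2)c(OC)c(OC)c1OC | intermediate
12 | chloro[4-oxo-6-(2,3,4,5-tetramethoxyphenyl)-4H-pyran-2-yl]zinc (LiCl complex) | COc1cc(-c2cc(=O)cc([Zn]Cl)o2)c(OC)c(OC)c1OC | intermediate
13 | 2-iodo-6-(2,3,4,5-tetramethoxyphenyl)-4H-pyran-4-one | COc1cc(-c2cc(=O)cc(I)o2)c(OC)c(OC)c1OC | intermediate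
14 | chloro[4-oxo-6-(2,3,4,5-tetramethoxyphenyl)-4H-pyran-2-yl]magnesium (LiCl complex) | COc1cc(-c2cc(=O)cc([Mg]Cl)o2)c(OC)c(OC)c1OC | intermediate
15 | racemic 4-hydroxy-3-methoxy-4-[4-oxo-6-(2,3,4,5-tetramethoxyphenyl)-4H-pyran-2-yl]cyclobut-2-en-1-one | COC1=CC(=O)C1(O)c1cc(=O)cc(-c2cc(OC)c(OC)c(OC)c2OC)o1 | intermediate
16 | (3Z)-4-hydroxy-3-methoxy-4-[4-oxo-6-(2,3,4,5-tetramethoxyphenyl)-4H-pyran-2-yl]buta-1,3-dien-1-one (pyranonyl syn to the ketene arm) | O=C=C/C(OC)=C(/O)c1cc(=O)cc(-c2cc(OC)c(OC)c(OC)c2OC)o1 | intermediate
17 | racemic 8-hydroxy-7-methoxy-2-(2,3,4,5-tetramethoxyphenyl)-4aH-chromene-4,5-dione | COC1=CC(=O)C2C(=O)C=C(c3cc(OC)c(OC)c(OC)c3OC)OC2=C1O | intermediate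
18 | 5,8-dihydroxy-7-methoxy-2-(2,3,4,5-tetramethoxyphenyl)-4H-chromen-4-one | COc1cc(O)c2c(=O)cc(-c3cc(OC)c(OC)c(OC)c3OC)oc2c1O | intermediate
19 | 5-hydroxy-7,8-dimethoxy-2-(2,3,4,5-tetramethoxyphenyl)-4H-chromen-4-one | COc1cc(-c2cc(=O)c3c(O)cc(OC)c(OC)c3o2)c(OC)c(OC)c1OC | target

Total step count: 9
Longest linear sequence: 8 steps (steps 2 to 9, from 4); step 1 is the convergent branch.

**Steps most likely to fail**

**1. Step 8.**
- Risk: the six-electron closure onto the electron-poor, partly aromatic pyranone double bond may be slower than the competing fates of the ketene. These are dimerisation, capture by hydroxyl groups and reclosure to the cyclobutenone, so material could be lost to oligomerisation.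
- Fallback: a Baker–Venkataraman flavone synthesis, all known chemistry, which sets out from 7 and comes back at 19.
- First, 7 is esterified in pyridine with purchased 1-(2-hydroxy-3,4,6-trimethoxyphenyl)ethanone (CC(=O)c1c(O)c(OC)c(OC)cc1OC). This gives 2-acetyl-3,5,6-trimethoxyphenyl 2,3,4,5-tetramethoxybenzoate F1.
- KOH in pyridine at 50 °C then moves the aroyl group to carbon (Baker–Venkataraman rearrangement). The product is 1-(2-hydroxy-3,4,6-trimethoxyphenyl)-3-(2,3,4,5-tetramethoxyphenyl)propane-1,3-dione F2.
- Catalytic H2SO4 in acetic acid at 100 °C cyclodehydrates F2 to 5,7,8-trimethoxy-2-(2,3,4,5-tetramethoxyphenyl)-4H-chromen-4-one F3.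
- BCl3 (1.1 equiv) in CH2Cl2 at −78 → 0 °C removes only the C5 methyl group, which is chelated to the C4 carbonyl, and gives 19.

**2. Step 7.**
- Risk: the isopropyl Grignard reagent may attack the iodopyranone by addition–elimination or at the carbonyl instead of exchanging. The metalated pyranone may add to unreacted iodide. Proton transfer or conjugate addition may occur at the free vinylic position of the semisquarate.
- Fallback: C–H lithiation in place of halogen–metal exchange, which sets out from 11, leaves out iodide 13 and comes back at 15.
- Compound 11 is treated with lithium 2,2,6,6-tetramethylpiperidide (from the amine and nBuLi) in THF at −78 °C with a short contact time. This non-nucleophilic base should give [4-oxo-6-(2,3,4,5-tetramethoxyphenyl)-4H-pyran-2-yl]lithium F4.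
- F4 is more nucleophilic than 14. It is cannulated at once into 3 at −78 °C and quenched cold with aq NH4Cl to give 15.
- The models are the lithium amide deprotonations beside the heteroatom in isoflavones, N-alkyl-4-pyridones and N-alkyl-4-quinolones. Site control is expected to be weaker than in the zincation.

**3. Step 9.**
- Risk: chemoselectivity may be lost through a second methylation at O5, or the hydroquinone may be oxidised by air in the basic medium.
- Fallback: the C8 methyl group is put on before ring A exists. This sets out from 15 and comes back at 19.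
- The tertiary hydroxyl of 15 is methylated with MeI and Ag2O in acetonitrile at rt. The product is racemic 3,4-dimethoxy-4-[4-oxo-6-(2,3,4,5-tetramethoxyphenyl)-4H-pyran-2-yl]cyclobut-2-en-1-one F5.
- Heating F5 under the conditions of step 8 should run the same opening and closure, because methoxy also rotates outward. It delivers 19 directly: the ketene carbonyl becomes the C5 hydroxyl and the C8 oxygen already carries its methyl group. No free hydroquinone is handled.

**Further compounds**
F1 | step 8 | 2-acetyl-3,5,6-trimethoxyphenyl 2,3,4,5-tetramethoxybenzoate | CC(=O)c1c(OC(=O)c2cc(OC)c(OC)c(OC)c2OC)c(OC)c(OC)cc1OC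
F2 | step 8 | 1-(2-hydroxy-3,4,6-trimethoxyphenyl)-3-(2,3,4,5-tetramethoxyphenyl)propane-1,3-dione | COc1cc(C(=O)CC(=O)c2c(O)c(OC)c(OC)cc2OC)c(OC)c(OC)c1OC
F3 | step 8 | 5,7,8-trimethoxy-2-(2,3,4,5-tetramethoxyphenyl)-4H-chromen-4-one | COc1cc(-c2cc(=O)c3c(OC)cc(OC)c(OC)c3o2)c(OC)c(OC)c1OC
F4 | step 7 | [4-oxo-6-(2,3,4,5-tetramethoxyphenyl)-4H-pyran-2-yl]lithium | COc1cc(-c2cc(=O)cc([Li])o2)c(OC)c(OC)c1OC
F5 | step 9 | racemic 3,4-dimethoxy-4-[4-oxo-6-(2,3,4,5-tetramethoxyphenyl)-4H-pyran-2-yl]cyclobut-2-en-1-one | COC1=CC(=O)C1(OC)c1cc(=O)cc(-c2cc(OC)c(OC)c(OC)c2OC)o1
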